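The constants were set for the occasion; the flask was simulated.

Count the half-lives in the flask before reading any curve.

solid substrate 0.50 mM; time 3.0 min

- which holds at 3.0 min: what has brought the reaction to rest, or that it has not come to rest (for what has run out or reacted, a solid counts together with what of it has only dissolved) (all of the solid substrate has reacted / forward and back rates have come level / it is still moving)
- amount of ring at 3.0 min, in percent of the solid substrate charged

- a species is counted by the solid substrate in it: one open dimer counts as two
- amounts and yields of ring count crystals too
- a step written with two of one species runs at k times the square of its concentration and takes two of it each time
- given per volume of solution although it is solid: crystals, solid substrate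
- at the start none of the solid substrate is in solution
- what has only dissolved of solid substrate counts as not reacted
- the reaction counts as stopped when no species that holds the solid substrate changes by six tenths of a point or more over the second half of the time
- run time (flask): 3.0 min

    solid substrate ⇌ starting material, rate k1*(cs1 - [starting material]) while solid is left; crystals form when [starting material] > cs1 (cs1 = 0.36 mM, k1 = 0.037 s⁻¹)
    ring ⇌ isomer of the product (K2 = 0.11, k2 = 0.16 s⁻¹)
    starting material → ring (k3 = 0.011 s⁻¹)
    starting material + starting material ⇌ open dimer (K4 = 1400 M⁻¹, k4 = 21 M⁻¹ s⁻¹)
    crystals ⇌ ring, rate k5*(cs5 - [ring]) while solid is left; crystals form when [ring] > cs5 (cs5 = 0.17 mM, k5 = 2.0 s⁻¹)

Solid substrate dissolves to starting material, which closes to ring or pairs to open dimer. Dissolved ring passes into crystals and isomer of the product. Two times matter. The first is the closure half-life, the time in which ring closure, taken by itself, halves the starting material: 63.0 s. The second is the reading time, 180 s.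

The gap to solubility halves in 18.7 s and open dimer falls apart with a half-life of 46.2 s, both shorter than the closure half-life but of like size, so these steps delay material on its way to closure and the count below gives a bound, not a figure. Ring and isomer of the product relax in 0.429 s, far shorter than the reading time.

The flask therefore gets 2.86 half-lives. Material closing from the first moment is down to 13.8%, and later entry and a stay in open dimer hold back more. My reckoning stops at a bound: the flask is still moving, with unclosed material above that floor. Saturated ring carries 3.74% as isomer of the product, which puts ring below 82.5%.

The forecast, which names a figure where this reckoning gives a ceiling, says it is still moving and 62%, as starting material and open dimer “keep draining slowly into the ring”.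

The flask gives it is still moving, with ring at 63.1% and starting material plus open dimer at 33.1%.

The flask left until 5.0 min gets 1.90 closure half-lives more. Over them its starting material falls from 20.5% to 9.75%, a logarithmic mean of 14.5% of the charge. Each half-life turns 0.693 of that mean into ring, which comes to 19 percentage points. Isomer of the product stands at 3.75% there, and ring stands at 82.3%, up 19 points.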